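**Retrosynthetic overview**
1. Target 6 ⇒ dienal 5: disconnect the C15–OCH3 ester bond together with the C13–H bond, by a carbene-catalysed redox esterification of the (13E)-enal (new step; C–O bond formation that also sets C13).
2. 5 ⇒ 4 ⇒ 3: the C8(17) alkene comes from anti-elimination of the 8α-hydroxyl; the enal comes from oxidative 1,3-transposition of the C13 vinyl carbinol.
3. 3 ⇒ 2 ⇒ 1: the C18–O bond comes from site-selective enzymatic C–H hydroxylation of the 4α-methyl of (−)-sclareol (sets C4), followed by O-acetylation.
4. Rings: none is formed. Rings A and B (trans-decalin with C5, C9, C10) are taken intact from sclareol.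

Assumption: the SMILES is read as the normal-labdane isomer with 4α-CH2OAc/4β-CH3, 5α-H, 9β side chain and 10β-CH3, i.e. methyl (13R)-18-acetoxylabd-8(17)-en-15-oate (4R,5R,9S,10R,13R); (−)-sclareol is taken as the cheap commercial starting material.

**Step 1**
Reactants: 1 (−)-sclareol
Product: 2 18-hydroxysclareol
Conditions: Cunninghamella sp. (e.g. NRRL 5695; Mucor plumbeus as alternative), growing culture, air, 1 fed in DMF/Tween 80 (0.5 g/L), 27 °C, 6 d; EtOAc extraction, SiO2
Reagents that add atoms: dioxygen, O=O
Why: Fungal cytochrome P450 monooxygenation (hydrogen abstraction by the ferryl-oxo haem, then oxygen rebound) of sclareol is a precedented (as recalled from the literature) whole-cell biotransformation that gives the 18-alcohol among its main products; the exposed equatorial 4α-methyl is oxidised rather than the 1,3-diaxially shielded 4β-methyl, so the new C18–O bond fixes C4 as R, and the 2α-, 3β- and dihydroxylated co-metabolites are removed by chromatography (expect roughly 15–25%).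

**Step 2**
Reactants: 2 18-hydroxysclareol
Product: 3 18-acetoxysclareol
Conditions: Ac2O (1.2 equiv), pyridine, 0 °C to rt
Reagents that add atoms: acetic anhydride, CC(=O)OC(C)=O
Why: Chemoselective O-acylation; only the primary 18-hydroxyl reacts, the two tertiary hydroxyls are inert to Ac2O/pyridine, and no stereocentre is touched.

**Step 3**
Reactants: 3 18-acetoxysclareol
Product: 4 (13E)-8α-hydroxy-15-oxolabd-13-en-18-yl acetate
Conditions: [C5H5NH][CrO3Cl] (3 equiv), NaOAc (0.5 equiv), Celite, CH2Cl2, rt, 6 h; SiO2 separation of the 13E isomer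
Reagents that add atoms: pyridinium chlorochromate, [O-][Cr](=O)(=O)Cl.c1cc[nH+]cc1 (supplies the C15 carbonyl oxygen)
Why: Babler–Dauben oxidative 1,3-transposition of the tertiary vinyl carbinol: a [3,3] shift within the hexavalent chromium ester moves oxygen to C15 and oxidation gives the aldehyde, which erases the C13 carbinol centre; the tertiary 8α-hydroxyl and the acetate are not oxidised, and of the E/Z mixture (about 2:1) only the 13E isomer is carried on (the 13Z isomer can be re-equilibrated with catalytic iodine and recycled).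

**Step 4**
Reactants: 4 (13E)-8α-hydroxy-15-oxolabd-13-en-18-yl acetate
Product: 5 (13E)-15-oxolabda-8(17),13-dien-18-yl acetate
Conditions: SOCl2 (1.5 equiv), pyridine (6 equiv), CH2Cl2, −78 °C, 30 min; AgNO3-impregnated SiO2 if endocyclic isomers must be removed
Reagents that add atoms: none
Why: Regioselective E2 dehydration: the sulfur-activated equatorial 8α-oxygen has no anti-periplanar ring hydrogen, only a hydrogen of the axial C17 methyl can be anti, so the exocyclic C8(17) alkene predominates at low temperature; the enal and acetate are inert and C9 is not epimerised.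

**Step 5**
Reactants: 5 (13E)-15-oxolabda-8(17),13-dien-18-yl acetate
Product: 6 methyl (13R)-18-acetoxylabd-8(17)-en-15-oate
Conditions: 5-(hydroxydiphenylmethyl)-2-mesityl-6,7-dihydro-5H-pyrrolo[2,1-c][1,2,4]triazol-2-ium tetrafluoroborate (10 mol%; whichever enantiomer delivers hydrogen to the Si face of C13), iPr2NEt (20 mol%), MeOH (3 equiv), toluene, 0 °C to rt
Reagents that add atoms: methanol, CO
Why: Proposed new method: diastereoselective carbene-catalysed redox esterification of a β,β-dialkyl enal. The carbene adds to the C15 aldehyde and proton transfer gives the catalyst-bound homoenolate (extended Breslow species) with nucleophilic C13; the catalyst's tertiary hydroxyl hydrogen-bonds the enol oxygen, holds the dienol planar and places the diphenylcarbinol over one face, so methanol protonates C13 on the open Si face of the geometrically pure 13E substrate and sets 13R; tautomerisation gives the acylated catalyst, which methanol cleaves to form the C15–OCH3 bond and release the carbene (internal redox, no external reductant). The closest known reaction type is the carbene-catalysed redox esterification of enals through β-protonation, whose enantioselective form has so far been shown essentially for β-aryl-substituted enals; a β-carbon carrying only CH3 and CH2 groups under catalyst control next to a remote terpenoid core has not been shown.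

**Compound list**
1 | (−)-sclareol, (13R)-labd-14-ene-8α,13-diol | C[C@@]1(O)CC[C@H]2C(C)(C)CCC[C@]2(C)[C@H]1CC[C@@](C)(O)C=C | starting material
2 | 18-hydroxysclareol, (4R,13R)-labd-14-ene-8α,13,18-triol (CH2OH is the equatorial 4α carbon, CH3 is 4β) | C[C@@]1(O)CC[C@H]2[C@](C)(CO)CCC[C@]2(C)[C@H]1CC[C@@](C)(O)C=C | intermediate
3 | 18-acetoxysclareol, (13R)-8α,13-dihydroxylabd-14-en-18-yl acetate | C[C@@]1(O)CC[C@H]2[C@](C)(COC(C)=O)CCC[C@]2(C)[C@H]1CC[C@@](C)(O)C=C | intermediate
4 | (13E)-8α-hydroxy-15-oxolabd-13-en-18-yl acetate | C[C@@]1(O)CC[C@H]2[C@](C)(COC(C)=O)CCC[C@]2(C)[C@H]1CC/C(C)=C/C=O | intermediate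
5 | (13E)-15-oxolabda-8(17),13-dien-18-yl acetate | C=C1CC[C@H]2[C@](C)(COC(C)=O)CCC[C@]2(C)[C@H]1CC/C(C)=C/C=O | intermediate
6 | methyl (13R)-18-acetoxylabd-8(17)-en-15-oate (4R,5R,9S,10R,13R) | C=C1CC[C@H]2[C@](C)(COC(C)=O)CCC[C@]2(C)[C@H]1CC[C@@H](C)CC(=O)OC | target

**Totals**
Total step count: 5. Longest linear sequence: 5 steps (1 → 6).

**Steps most likely to fail**

Step 5 (the new step). Risks: modest facial selectivity at C13, slow turnover with the β,β-dialkyl enal, and partial carbene-catalysed methanolysis of the 18-acetate. Fallback with known chemistry, setting out from 5 and returning at 6: iminium-type transfer hydrogenation with the morpholinium salt of (R)-TRIP (the enantiomer that turns citral into (R)-citronellal) and Hantzsch ester in dioxane at 50 °C, a process that is convergent for E/Z enal mixtures, gives (13R)-15-oxolabd-8(17)-en-18-yl acetate F7. Pinnick oxidation (NaClO2, NaH2PO4, 2-methyl-2-butene, tBuOH/H2O) gives (13R)-18-acetoxylabd-8(17)-en-15-oic acid F8, and Me3SiCHN2 in MeOH/toluene gives 6.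

Step 1. Risks: low yield and difficult separation from the 2α-, 3β- and dihydroxylated metabolites. Fallback that replaces undirected enzymatic C18 oxidation by a hydroxyl-directed chemical C–H oxygenation, setting out from 1 and returning at 2:
- C3-selective hydroxylation of sclareol (cytochrome P450 BM3 variant in E. coli whole cells, or a fungal culture chosen from a panel for the 3β-alcohol) gives 3β-hydroxysclareol F1.
- Et2SiH2 with [Ir(cod)OMe]2 (THF, rt) silylates the secondary hydroxyl to the 3-O-diethylsilyl ether F2.
- [Ir(cod)OMe]2/3,4,7,8-tetramethyl-1,10-phenanthroline with norbornene (THF, 100 °C) silylates the equatorial 4α-methyl C–H and closes the oxasilolane F3. The hindered vinyl group is the main liability of this stage.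
- H2O2/KHCO3 (Tamao–Fleming) gives 3β,18-dihydroxysclareol F4.
- 1,1'-Thiocarbonyldiimidazole closes the cyclic 3,18-thionocarbonate F5.
- Bu3SnH/AIBN (toluene, reflux) followed by NaOH/MeOH cleaves only the secondary C3–O bond and delivers 2.

Step 3. Risks: acid-promoted attack of the free 8α-hydroxyl on C13 (manoyl-oxide-type ethers, or conjugate addition to the enal) and loss of material as the 13Z isomer. Fallback that separates transposition from oxidation, setting out from 3 and returning at 4: redox-neutral 1,3-transposition with OV(OSiPh3)3 (2 mol%, xylene, 140 °C) gives (13E)-18-acetoxylabd-13-ene-8α,15-diol F6 after separation of the E isomer, and chemoselective allylic oxidation with MnO2 in CH2Cl2 gives 4.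

**Further compounds**
F1 | step 1 | 3β-hydroxysclareol, (13R)-labd-14-ene-3β,8α,13-triol | C[C@@]1(O)CC[C@H]2C(C)(C)[C@@H](O)CC[C@]2(C)[C@H]1CC[C@@](C)(O)C=C
F2 | step 1 | 3β-O-(diethylsilyl)sclareol-3β-ol ether, (13R)-3β-(diethylsilyloxy)labd-14-ene-8α,13-diol | C[C@@]1(O)CC[C@H]2C(C)(C)[C@@H](O[SiH](CC)CC)CC[C@]2(C)[C@H]1CC[C@@](C)(O)C=C
F3 | step 1 | 3β-O,18-C-(diethylsilanediyl) oxasilolane of (13R)-labd-14-ene-3β,8α,13-triol | C[C@@]1(O)CC[C@H]2[C@]3(C)C[Si](CC)(CC)O[C@H]3CC[C@]2(C)[C@H]1CC[C@@](C)(O)C=C
F4 | step 1 | 3β,18-dihydroxysclareol, (13R)-labd-14-ene-3β,8α,13,18-tetraol | C[C@@]1(O)CC[C@H]2[C@](C)(CO)[C@@H](O)CC[C@]2(C)[C@H]1CC[C@@](C)(O)C=C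
F5 | step 1 | cyclic 3β,18-O-thionocarbonate of (13R)-labd-14-ene-3β,8α,13,18-tetraol | C[C@@]1(O)CC[C@H]2[C@]3(C)COC(=S)O[C@H]3CC[C@]2(C)[C@H]1CC[C@@](C)(O)C=C
F6 | step 3 | (13E)-18-acetoxylabd-13-ene-8α,15-diol | C[C@@]1(O)CC[C@H]2[C@](C)(COC(C)=O)CCC[C@]2(C)[C@H]1CC/C(C)=C/CO
F7 | step 5 | (13R)-15-oxolabd-8(17)-en-18-yl acetate | C=C1CC[C@H]2[C@](C)(COC(C)=O)CCC[C@]2(C)[C@H]1CC[C@@H](C)CC=O
F8 | step 5 | (13R)-18-acetoxylabd-8(17)-en-15-oic acid | C=C1CC[C@H]2[C@](C)(COC(C)=O)CCC[C@]2(C)[C@H]1CC[C@@H](C)CC(=O)O
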